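The bicyclo[2.2.1]heptane core holds a one-carbon bridge, C15, between quaternary C5 and C2. Putting an oxygen into the C15–C2 bond turns ring C plus bridge into a δ-lactone. In it, ketene acetal C5=C15, the ring oxygen, C2 and an enol ether C1=C10 make up a Claisen array. A single Ireland–Claisen ring contraction then forges the crowded C5–C10 bond and closes ring C. It relays the C2 carbinol configuration to C5 and C10, and leaves C15 and a C1=C2 methyl enol ether on the same face for bridge closure. The precursor is a cis-2,4-disubstituted α-vinyl δ-lactone whose C2 carries a (Z)-methoxyalkenyl group attached to bromocyclohexene ring A.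

Key step: step 23

Numbering used throughout: C1 CH(OMe), C2 the bridgehead CH next to it, C3 CH2, C4 CH(iPr), C5 quaternary bridgehead, C6 and C7 the CH2CH2 of ring B, C8 C(CH3), C9 and C10 the ring-fusion CH, C11 C(OH)CH3, C12 CHOH, C13 CH2, C14 CHBr, C15 the bridging CH2. Ring A = C8, C9, C11–C14; ring B = C5–C10; ring C = C1–C5 and C10.

Assumption: the quinidine-derived catalyst (DHQD)2AQN is taken to give the (S)-half-ester in step 13; should the sense of induction be the reverse, its pseudoenantiomer (DHQ)2AQN is used and nothing else changes.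

Remarks on the chemistry:
- (a) A geranyl ester cyclised as such would leave two methyl groups on C8. Its E-methyl group is therefore oxidised first and becomes C7.
- (b) A free C15 acid would add across the C1=C2 enol ether. The rearranged product is therefore kept as its silyl ester and reduced directly.
- (c) C6=C7 is saturated last, when no other alkene is left.
- (d) The configurations of the lactone and of the rearranged ester agree atom by atom with the target. C4, C8, C9 and C14 are unchanged, and 2R maps onto 5S,10S through the boat, so no centre needs revision.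

Step 1
Reactants: 1 geraniol; 2 (1S)-camphanic chloride
Product: 3 geranyl (1S)-camphanate
Conditions: Et3N, DMAP (cat.), CH2Cl2, 0 °C to rt
Reagents that add atoms: none
Why: DMAP-catalysed acylation of a primary alcohol; the enantiopure, electron-poor ester protects C10–O, deactivates the C9=C11 alkene towards Br+ and later lets the two ring A antipodes be separated as diastereomers.

Step 2
Reactants: 3 geranyl (1S)-camphanate
Product: 4 (2E,6E)-8-hydroxy-3,7-dimethylocta-2,6-dienyl (1S)-camphanate
Conditions: SeO2 (cat.), t-BuOOH, salicylic acid (cat.), CH2Cl2, rt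
Reagents that add atoms: selenium dioxide, O=[Se]=O (oxygen carrier); tert-butyl hydroperoxide, CC(C)(C)OO (terminal oxygen source)
Why: Selenium dioxide allylic oxidation (ene reaction, then [2,3]-sigmatropic shift) takes place at the E-methyl group of the more electron-rich distal alkene and so provides the oxygenated carbon that will become C7.

Step 3
Reactants: 4 8-hydroxygeranyl camphanate
Product: 5 (2E,6E)-8-(tert-butyldiphenylsilyloxy)-3,7-dimethylocta-2,6-dienyl (1S)-camphanate
Conditions: TBDPSCl, imidazole, CH2Cl2, rt
Reagents that add atoms: tert-butyldiphenylsilyl chloride, CC(C)(C)[Si](Cl)(c1ccccc1)c1ccccc1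
Why: Standard silylation of a primary allylic alcohol; a bulky silyl ether, unlike an acyl group, cannot capture the C8 cation through a carbonyl oxygen, and it deactivates C14=C8 less than the ester deactivates C9=C11.

Step 4
Reactants: 5 silyloxygeranyl camphanate
Product: 6 [(1R,5S,6R)-5-bromo-6-(tert-butyldiphenylsilyloxymethyl)-2,6-dimethylcyclohex-2-en-1-yl]methyl (1S)-camphanate (ring A: C9 R, C14 S, C8 R; Br, C7 and C10 equatorial, C8 methyl axial)
Conditions: Et2SBr·SbCl5Br, MeNO2, −25 °C, 10 min; aq. Na2SO3/NaHCO3; chromatography, crystallisation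
Reagents that add atoms: bromodiethylsulfonium bromopentachloroantimonate, CC[S+](Br)CC.Cl[Sb-](Cl)(Cl)(Cl)(Cl)Br
Why: Bromonium-induced cation–olefin cyclisation: Br+ goes to the more electron-rich C14=C8 alkene and C9=C11 attacks C8 anti to bromine through a chair, so that Br, C7 (from the E-substituent) and C10 (from the E-alkene) end equatorial and the C8 methyl axial, and loss of the axial C12 proton should give the endocyclic alkene as in strong-acid cyclisations of geranyl esters; the reagent has no facial bias, so both ring A antipodes form as camphanate diastereomers, and the required one is isolated and assigned by X-ray analysis against the camphanate.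

Step 5
Reactants: 6 bromocyclised silyl ether
Product: 7 [(1R,5S,6R)-5-bromo-6-(hydroxymethyl)-2,6-dimethylcyclohex-2-en-1-yl]methyl (1S)-camphanate
Conditions: HF·pyridine, THF, 0 °C to rt
Reagents that add atoms: none
Why: Fluoride-driven Si–O cleavage under mildly acidic conditions leaves the ester, the alkene and the equatorial bromide untouched.

Step 6
Reactants: 7 C7 alcohol
Product: 8 [(1R,5S,6R)-5-bromo-6-formyl-2,6-dimethylcyclohex-2-en-1-yl]methyl (1S)-camphanate
Conditions: Dess–Martin periodinane, CH2Cl2, rt
Reagents that add atoms: none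
Why: Dess–Martin oxidation of a neopentyl alcohol; the aldehyde has no α-hydrogen, so neither epimerisation at C8 nor loss of HBr can follow.

Step 7
Reactants: 8 C7 aldehyde
Product: 9 [(1R,5S,6S)-5-bromo-6-ethenyl-2,6-dimethylcyclohex-2-en-1-yl]methyl (1S)-camphanate
Conditions: Ph3PCH3Br, KN(SiMe3)2, THF, 0 °C; then 8, −78 to 0 °C
Reagents that add atoms: methyltriphenylphosphonium bromide, C[P+](c1ccccc1)(c1ccccc1)c1ccccc1.[Br-]
Why: Wittig methylenation with the small ylide reaches the hindered aldehyde faster than either ester carbonyl, and the equatorial C14–Br bond has no antiperiplanar hydrogen for E2 loss.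

Step 8
Reactants: 9 vinyl camphanate
Product: 10 [(1R,5S,6S)-5-bromo-6-ethenyl-2,6-dimethylcyclohex-2-en-1-yl]methanol
Conditions: K2CO3 (cat.), MeOH, rt
Reagents that add atoms: none
Why: Base-catalysed transesterification releases the C10 alcohol and removes the resolving group under conditions too mild to displace or eliminate the hindered secondary bromide.

Step 9
Reactants: 10 ring A alcohol
Product: 11 (1R,5S,6S)-5-bromo-6-ethenyl-2,6-dimethylcyclohex-2-ene-1-carbaldehyde
Conditions: Dess–Martin periodinane, pyridine, CH2Cl2, 0 °C
Reagents that add atoms: none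
Why: Dess–Martin oxidation buffered with pyridine gives the β,γ-unsaturated aldehyde without acid or strong base, so C9 keeps its equatorial (thermodynamically preferred) substituent and the alkene stays at C11=C12; 11 is used at once.

Step 10
Reactants: 12 methyl (E)-4-methylpent-2-enoate; 13 dimethyl malonate
Product: 14 trimethyl 2-(propan-2-yl)propane-1,1,3-tricarboxylate (racemic)
Conditions: NaOMe (cat.), MeOH, reflux
Reagents that add atoms: none
Why: Michael addition of a malonate anion to an enoate builds the five-carbon chain around C4; the new centre is racemic and disappears in the symmetric diacid that follows.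

Step 11
Reactants: 14 triester
Product: 15 3-(propan-2-yl)pentanedioic acid
Conditions: 6 M aq. HCl, reflux
Reagents that add atoms: water, O
Why: Acid hydrolysis of the three esters followed by thermal decarboxylation of the malonic acid gives the prochiral diacid.

Step 12
Reactants: 15 3-isopropylglutaric acid
Product: 16 3-isopropylglutaric anhydride (4-(propan-2-yl)oxane-2,6-dione)
Conditions: Ac2O, reflux; distillation
Reagents that add atoms: none
Why: Dehydration with acetic anhydride closes the six-membered cyclic anhydride needed for desymmetrisation.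

Step 13
Reactants: 16 3-isopropylglutaric anhydride
Product: 17 (3S)-5-methoxy-5-oxo-3-(propan-2-yl)pentanoic acid
Conditions: MeOH, (DHQD)2AQN (cat.), Et2O, −40 °C
Reagents that add atoms: methanol, CO
Why: Catalytic desymmetrising alcoholysis of a prochiral cyclic anhydride, in which the cinchona alkaloid acts as a chiral general base and directs methanol to one enantiotopic carbonyl group, sets C4.

Step 14
Reactants: 17 (S)-half-ester; 18 diethyl (methoxymethyl)phosphonate
Product: 20 (3R)-6-(diethoxyphosphoryl)-6-methoxy-5-oxo-3-(propan-2-yl)hexanoic acid (epimers at C1), via lithiated phosphonate 19 (not isolated)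
Conditions: 18 (3.3 equiv), LiN(iPr)2, THF, −78 °C; then 17, −78 to −30 °C; 1 M HCl
Reagents that add atoms: none
Why: Acylation of a phosphonate carbanion by an ester: the first equivalent of 19 masks the acid as its unreactive lithium carboxylate, the second attacks the methyl ester (future C2) and the third deprotonates the product so that the ketone is not attacked again, while C4, β to both carbonyl groups, cannot epimerise.

Step 15
Reactants: 20 ketophosphonate acid
Product: 21 methyl (3R)-6-(diethoxyphosphoryl)-6-methoxy-5-oxo-3-(propan-2-yl)hexanoate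
Conditions: Me3SiCHN2, toluene/MeOH, 0 °C
Reagents that add atoms: (trimethylsilyl)diazomethane, C[Si](C)(C)C=[N+]=[N-]
Why: O-Methylation of the carboxylic acid with a diazoalkane avoids base that would alkylate the acidic C1 position.

Step 16
Reactants: 22 benzeneselenenyl chloride; 23 ethyl vinyl ether
Product: 25 (phenylselanyl)acetaldehyde, via chloro ether 24 (not isolated)
Conditions: CH2Cl2, −78 °C; then aq. NaHCO3, THF, rt
Reagents that add atoms: water, O
Why: Electrophilic selenenylation of an enol ether (chloride ends on the acetal carbon) and hydrolysis of the α-chloro ether give a two-carbon vinyl cation equivalent.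

Step 17
Reactants: 11 ring A aldehyde; 21 ketophosphonate ester
Product: 26 methyl (3R,6Z)-7-[(1R,5S,6S)-5-bromo-6-ethenyl-2,6-dimethylcyclohex-2-en-1-yl]-6-methoxy-5-oxo-3-(propan-2-yl)hept-6-enoate
Conditions: Ba(OH)2, THF/H2O (40:1), rt
Reagents that add atoms: none
Why: Horner–Wadsworth–Emmons olefination under mild hydroxide conditions suited to base-sensitive aldehydes; reversible addition and the α-branched aldehyde place C9 trans to the acyl carbon C2 (Z descriptor, since OMe outranks C2), which is the geometry the key step needs.

Step 18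
Reactants: 26 α-methoxy enone
Product: 27 methyl (3R,5R,6Z)-7-[ring A as in 26]-5-hydroxy-6-methoxy-3-(propan-2-yl)hept-6-enoate
Conditions: (S)-2-methyl-CBS-oxazaborolidine (cat.), catecholborane, toluene, −78 °C
Reagents that add atoms: none
Why: Corey–Bakshi–Shibata reduction in which the α-methoxyalkenyl group acts as the large and the C3 methylene as the small ketone substituent, so that the (S)-catalyst should give the (2R)-alcohol irrespective of the remote centres; catecholborane at low temperature leaves ester and alkenes alone.

Step 19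
Reactants: 27 hydroxy ester
Product: 28 (3R,5R,6Z)-7-[ring A as in 26]-5-hydroxy-6-methoxy-3-(propan-2-yl)hept-6-enoic acid
Conditions: LiOH, THF/H2O, 0 °C to rt; NaH2PO4 to pH 5
Reagents that add atoms: lithium hydroxide, [Li+].[OH-]
Why: Saponification of an unhindered methyl ester; work-up at pH 5 protects the acid-labile enol ether.

Step 20
Reactants: 28 hydroxy acid
Product: 29 (4R,6R)-6-{(1Z)-2-[(1R,5S,6S)-5-bromo-6-ethenyl-2,6-dimethylcyclohex-2-en-1-yl]-1-methoxyethenyl}-4-(propan-2-yl)oxan-2-one
Conditions: EDC·HCl, DMAP (cat.), CH2Cl2, rt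
Reagents that add atoms: none
Why: Carbodiimide-mediated (Steglich-type) lactonisation of a δ-hydroxy acid proceeds with retention at C2 and gives the chair lactone with both substituents equatorial (2,4-cis).

Step 21
Reactants: 29 δ-lactone; 25 (phenylselanyl)acetaldehyde
Product: 31 lactone 29 bearing a 1-hydroxy-2-(phenylselanyl)ethyl group at C5 trans to the isopropyl group (carbinol epimers), via lithium enolate 30 (not isolated)
Conditions: LiN(iPr)2, THF, −78 °C; then 25; AcOH, −78 °C
Reagents that add atoms: none
Why: Aldol addition of the lactone lithium enolate at its only enolisable position C5, anti to the neighbouring isopropyl group; the configurations at C5 and at the carbinol carbon are of no consequence because both are lost in steps 22 and 23.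

Step 22
Reactants: 31 β-hydroxy selenide
Product: 33 (3S,4S,6R)-3-ethenyl-6-{(1Z)-2-[(1R,5S,6S)-5-bromo-6-ethenyl-2,6-dimethylcyclohex-2-en-1-yl]-1-methoxyethenyl}-4-(propan-2-yl)oxan-2-one, via mesylate 32 (not isolated)
Conditions: MsCl, Et3N, 2-methyl-2-butene, CH2Cl2, 0 °C to rt
Reagents that add atoms: none
Why: Mesylation triggers anti elimination of the β-hydroxy selenide through a seleniranium ion (a regiospecific olefin synthesis), which gives the unconjugated vinyl group without base strong enough to move it into conjugation; the added alkene takes up the electrophilic selenium by-product before it can reach the enol ether.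

Step 23
Reactants: 33 α-vinyl δ-lactone
Product: 35 tert-butyldimethylsilyl (1S,2S,6S)-2-[(1R,5S,6S)-5-bromo-6-ethenyl-2,6-dimethylcyclohex-2-en-1-yl]-1-ethenyl-3-methoxy-6-(propan-2-yl)cyclohex-3-ene-1-carboxylate (C5 S, C10 S, C4 S), via silyl ketene acetal 34 (not isolated)
Conditions: KN(SiMe3)2, TBSCl, THF, −78 °C to rt; then toluene, 105 °C (base-washed glassware)
Reagents that add atoms: tert-butyldimethylsilyl chloride, CC(C)(C)[Si](C)(C)Cl
Why: KN(SiMe3)2 removes the doubly activated C5 proton (any conjugated ethylidene isomer gives the same dienolate by γ-deprotonation) and TBSCl traps it on oxygen as cyclic ketene acetal 34, whose C5=C15–O–C2–C1=C10 array undergoes a concerted suprafacial [3,3]-shift on heating. The closest known reaction type is the Ireland–Claisen ring contraction of 6-alkenyl δ-lactones to cyclohexenecarboxylic acids. Ring C (C5–C10–C1–C2–C3–C4) closes by sigmatropic contraction, since the C3–C4 tether allows only a boat resembling bicyclo[2.2.2]octane with C2 and C5 at the bridgeheads, in which C5–C10 forms while C2–O breaks and a six-membered lactone becomes a six-membered carbocycle. C5 is set by the C2 carbinol, because the ring-locked ketene acetal can be reached only on the face held by the lactone oxygen, so C15 lands on that face and the vinyl group points outward. C10 is set by the Z-enol ether geometry (C2 and C9 trans), which turns H-10 towards the tether and C9 outward, that is exo in the later norbornane. The step needs complete chirality transfer and O- rather than C-silylation, secured by the single accessible boat, the potassium enolate/silyl chloride pair and strictly aprotic handling that keeps both enol ethers intact, the acid being retained as silyl ester.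

Step 24
Reactants: 35 silyl ester
Product: 36 [(1S,2S,6S)-2-[(1R,5S,6S)-5-bromo-6-ethenyl-2,6-dimethylcyclohex-2-en-1-yl]-1-ethenyl-3-methoxy-6-(propan-2-yl)cyclohex-3-en-1-yl]methanol
Conditions: iBu2AlH, CH2Cl2, −78 to 0 °C; aq. potassium sodium tartrate
Reagents that add atoms: none
Why: Hydride reduction of the silyl ester to the primary alcohol with a reagent that does not reduce secondary alkyl bromides or enol ethers; no stereocentre is touched.

Step 25
Reactants: 36 divinyl alcohol
Product: 37 tricyclic enol ether alcohol (rings A, B and C; C1=C2 enol ether, C6=C7, C11=C12; C15H2OH axial on C5; C4, C5, C8, C9, C10, C14 as in the target)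
Conditions: second-generation Hoveyda–Grubbs catalyst (cat.), toluene, 80 °C, argon sparge
Reagents that add atoms: none
Why: Ring-closing metathesis of the only two monosubstituted alkenes closes cyclohexene ring B with loss of ethene; the trisubstituted alkene and enol ether are inert, the centres C5, C8, C9 and C10 dictate the trans-anti-trans fusion, and this fusion locks C15 axial over ring C for the next step.

Step 26
Reactants: 37 tricyclic enol ether alcohol
Product: 40 tetracyclic methyl ether (C15–C2 bridge closed, endo OMe and exo H at C1; C6=C7 and C11=C12 retained), via neopentyl triflate 38 (not isolated), via oxocarbenium triflate 39 (not isolated)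
Conditions: Tf2O, 2,6-di-tert-butyl-4-methylpyridine, CH2Cl2, −78 °C; Et3SiH, −78 to 0 °C
Reagents that add atoms: none
Why: Proposed new method: O-triflation puts a leaving group on axial C15 directly above C2 of the ring C enol ether, whose π-bond displaces triflate from the rear (5-exo-tet for the ring C2–C3–C4–C5–C15, with the C5–C15···C2 angle near 90° as an SN2 geometry demands) to give 2-methoxynorbornyl oxocarbenium ion 39, which Et3SiH should reduce from the exo face because the endo face is closed by the endo isopropyl group and the endo hydrogen on C3; C2 is fixed by the tether and C1 by this exo delivery; the closest known reaction types are enol ether participation in sulfonate solvolysis (π-route to 2-norbornyl cations), intramolecular keto tosylate alkylation to bicyclo[2.2.1]heptanones and ionic hydrogenation of oxocarbenium ions with silanes.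

Step 27
Reactants: 40 tetracyclic diene
Product: 41 11,12-epoxide of 40 (oxygen on the face of H-9 and H-14, opposite the C8 methyl group)
Conditions: mCPBA, CH2Cl2, 0 °C
Reagents that add atoms: 3-chloroperbenzoic acid, OOC(=O)c1cccc(Cl)c1
Why: Prilezhaev epoxidation picks the trisubstituted C11=C12 alkene over the disubstituted C6=C7 alkene flanked by two quaternary carbons, and attacks the face opposite the axial C8 methyl group, which fixes the C12–O configuration.

Step 28
Reactants: 41 epoxide
Product: 42 6,7-didehydro derivative of the target (trans-diaxial 11,12-diol)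
Conditions: HClO4 (cat.), THF/H2O, 0 °C to rt
Reagents that add atoms: water, O
Why: Acid-catalysed epoxide hydrolysis in which water attacks the tertiary carbon C11 with inversion; the electronic preference and the Fürst–Plattner rule coincide and give the trans-diaxial diol of the target.

Step 29
Reactants: 42 unsaturated diol
Product: 43 target CNP0130529.1
Conditions: 2-nitrobenzenesulfonylhydrazide, Et3N, CH2Cl2, rt
Reagents that add atoms: none
Why: Diimide reduction (concerted syn transfer of two hydrogens) saturates the only remaining alkene and cannot touch the C–Br bond, the ether or the diol; no stereocentre is formed.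

Compound list
1 | geraniol | CC(C)=CCC/C(C)=C/CO | starting material
2 | (1S)-camphanic chloride, (1S,4R)-4,7,7-trimethyl-3-oxo-2-oxabicyclo[2.2.1]heptane-1-carbonyl chloride | O=C(Cl)[C@@]12CC[C@@](C)(C(=O)O1)C2(C)C | starting material
3 | geranyl (1S)-camphanate | CC(C)=CCC/C(C)=C/COC(=O)[C@@]12CC[C@@](C)(C(=O)O1)C2(C)C | intermediate
4 | (2E,6E)-8-hydroxygeranyl (1S)-camphanate | OC/C(C)=C/CC/C(C)=C/COC(=O)[C@@]12CC[C@@](C)(C(=O)O1)C2(C)C | intermediate
5 | (2E,6E)-8-(TBDPS-oxy)geranyl (1S)-camphanate | CC(C)(C)[Si](OC/C(C)=C/CC/C(C)=C/COC(=O)[C@@]12CC[C@@](C)(C(=O)O1)C2(C)C)(c1ccccc1)c1ccccc1 | intermediate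
6 | bromocyclised ring A camphanate, C7 silyl ether | O=C(OC[C@@H]1C(C)=CC[C@H](Br)[C@@]1(C)CO[Si](c2ccccc2)(c2ccccc2)C(C)(C)C)[C@@]34CC[C@@](C)(C(=O)O3)C4(C)C | intermediate
7 | ring A camphanate, C7 alcohol | O=C(OC[C@@H]1C(C)=CC[C@H](Br)[C@@]1(C)CO)[C@@]23CC[C@@](C)(C(=O)O2)C3(C)C | intermediate
8 | ring A camphanate, C7 aldehyde | O=C(OC[C@@H]1C(C)=CC[C@H](Br)[C@@]1(C)C=O)[C@@]23CC[C@@](C)(C(=O)O2)C3(C)C | intermediate
9 | ring A camphanate, C8 vinyl | O=C(OC[C@@H]1C(C)=CC[C@H](Br)[C@@]1(C)C=C)[C@@]23CC[C@@](C)(C(=O)O2)C3(C)C | intermediate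
10 | ring A alcohol | OC[C@@H]1C(C)=CC[C@H](Br)[C@@]1(C)C=C | intermediate
11 | ring A aldehyde | O=C[C@@H]1C(C)=CC[C@H](Br)[C@@]1(C)C=C | intermediate
12 | methyl (E)-4-methylpent-2-enoate | CC(C)/C=C/C(=O)OC | starting material
13 | dimethyl malonate | COC(=O)CC(=O)OC | starting material
14 | trimethyl 2-(propan-2-yl)propane-1,1,3-tricarboxylate (racemic) | COC(=O)CC(C(C)C)C(C(=O)OC)C(=O)OC | intermediate
15 | 3-isopropylglutaric acid | CC(C)C(CC(=O)O)CC(=O)O | intermediate
16 | 3-isopropylglutaric anhydride | CC(C)C1CC(=O)OC(=O)C1 | intermediate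
17 | (S)-monomethyl 3-isopropylglutarate | COC(=O)C[C@@H](C(C)C)CC(=O)O | intermediate
18 | diethyl (methoxymethyl)phosphonate | CCOP(=O)(COC)OCC | starting material
19 | α-lithio diethyl (methoxymethyl)phosphonate | [Li]C(OC)P(=O)(OCC)OCC | intermediate
20 | α-methoxy-β-ketophosphonate acid | CCOP(=O)(OCC)C(OC)C(=O)C[C@@H](C(C)C)CC(=O)O | intermediate
21 | α-methoxy-β-ketophosphonate methyl ester | CCOP(=O)(OCC)C(OC)C(=O)C[C@@H](C(C)C)CC(=O)OC | intermediate
22 | benzeneselenenyl chloride | Cl[Se]c1ccccc1 | starting material
23 | ethyl vinyl ether | C=COCC | starting material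
24 | 1-chloro-1-ethoxy-2-(phenylselanyl)ethane | CCOC(Cl)C[Se]c1ccccc1 | intermediate
25 | (phenylselanyl)acetaldehyde | O=CC[Se]c1ccccc1 | intermediate
26 | (Z)-α-methoxy enone | COC(=O)C[C@H](C(C)C)CC(=O)/C(OC)=C/[C@@H]1C(C)=CC[C@H](Br)[C@@]1(C)C=C | intermediate
27 | (2R)-allylic alcohol ester | COC(=O)C[C@H](C(C)C)C[C@@H](O)/C(OC)=C/[C@@H]1C(C)=CC[C@H](Br)[C@@]1(C)C=C | intermediate
28 | δ-hydroxy acid | OC(=O)C[C@H](C(C)C)C[C@@H](O)/C(OC)=C/[C@@H]1C(C)=CC[C@H](Br)[C@@]1(C)C=C | intermediate
29 | 2,4-cis δ-lactone | O=C1O[C@H](C[C@@H](C(C)C)C1)/C(OC)=C/[C@@H]2C(C)=CC[C@H](Br)[C@@]2(C)C=C | intermediate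
30 | lithium enolate of 29 | [Li]OC=1O[C@H](C[C@@H](C(C)C)C=1)/C(OC)=C/[C@@H]2C(C)=CC[C@H](Br)[C@@]2(C)C=C | intermediate
31 | C5 aldol adduct (β-hydroxy selenide) | O=C1O[C@H](C[C@@H](C(C)C)[C@@H]1C(O)C[Se]c3ccccc3)/C(OC)=C/[C@@H]2C(C)=CC[C@H](Br)[C@@]2(C)C=C | intermediate
32 | mesylate of 31 | O=C1O[C@H](C[C@@H](C(C)C)[C@@H]1C(C[Se]c3ccccc3)OS(C)(=O)=O)/C(OC)=C/[C@@H]2C(C)=CC[C@H](Br)[C@@]2(C)C=C | intermediate
33 | α-vinyl δ-lactone (key-step precursor) | O=C1O[C@H](C[C@@H](C(C)C)[C@@H]1C=C)/C(OC)=C/[C@@H]2C(C)=CC[C@H](Br)[C@@]2(C)C=C | intermediate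
34 | cyclic TBS ketene acetal | C=CC1=C(O[Si](C)(C)C(C)(C)C)O[C@H](C[C@H]1C(C)C)/C(OC)=C/[C@@H]2C(C)=CC[C@H](Br)[C@@]2(C)C=C | intermediate
35 | ring C enol ether TBS ester (key-step product) | COC1=CC[C@@H](C(C)C)[C@](C=C)(C(=O)O[Si](C)(C)C(C)(C)C)[C@@H]1[C@@H]2C(C)=CC[C@H](Br)[C@@]2(C)C=C | intermediate
36 | C15 alcohol | COC1=CC[C@@H](C(C)C)[C@](C=C)(CO)[C@@H]1[C@@H]2C(C)=CC[C@H](Br)[C@@]2(C)C=C | intermediate
37 | tricyclic enol ether alcohol | COC1=CC[C@@H](C(C)C)[C@@]2(CO)C=C[C@@]3(C)[C@H]([C@H]12)C(C)=CC[C@@H]3Br | intermediate
38 | C15 triflate | COC1=CC[C@@H](C(C)C)[C@@]2(COS(=O)(=O)C(F)(F)F)C=C[C@@]3(C)[C@H]([C@H]12)C(C)=CC[C@@H]3Br | intermediate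
39 | oxocarbenium triflate | C[O+]=C1[C@H]2C[C@@H](C(C)C)[C@]3(C=C[C@@]4(C)[C@H]([C@H]13)C(C)=CC[C@@H]4Br)C2.[O-]S(=O)(=O)C(F)(F)F | intermediate
40 | tetracyclic methyl ether diene | CO[C@H]1[C@H]2C[C@@H](C(C)C)[C@]3(C=C[C@@]4(C)[C@H]([C@H]13)C(C)=CC[C@@H]4Br)C2 | intermediate
41 | 11,12-epoxide | CO[C@H]1[C@H]2C[C@@H](C(C)C)[C@]3(C=C[C@@]4(C)[C@H]([C@H]13)[C@@]5(C)O[C@H]5C[C@@H]4Br)C2 | intermediate
42 | 6,7-didehydro diol | CO[C@H]1[C@H]2C[C@@H](C(C)C)[C@]3(C=C[C@@]4(C)[C@H]([C@H]13)[C@](C)(O)[C@@H](O)C[C@@H]4Br)C2 | intermediate
43 | CNP0130529.1 | CO[C@H]1[C@H]2C[C@@H](C(C)C)[C@]3(CC[C@@]4(C)[C@H]([C@H]13)[C@](C)(O)[C@@H](O)C[C@@H]4Br)C2 | target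

Total step count: 29. Longest linear sequence: 22 steps (steps 1–9, then 17–29).

Steps most likely to fail

1. Step 26.
- What may go wrong: displacement at the neopentyl carbon may be too slow, so that the triflate rearranges. The oxocarbenium ion may lose H-10 or its methyl group before it is reduced. Hydride delivery may show poor facial selectivity.
- Fallback (known chemistry): it sets out from 37 and comes back at 40. Tosylation (TsCl, DMAP, pyridine) gives the enol ether tosylate F1. Mild hydrolysis (oxalic acid, wet THF) gives the keto tosylate F2. Kinetic deprotonation at C2 with KN(SiMe3)2 and intramolecular enolate alkylation close the bridge to the norbornanone F3. NaBH4 attacks the exo face and gives the endo alcohol F4. MeOTf with 2,6-di-tert-butyl-4-methylpyridine then methylates it to 40.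

2. Step 23.
- What may go wrong: the boat is crowded, since the isopropyl group and H-10 point at each other and C5 is fully substituted. The shift may therefore need temperatures at which the ketene acetal is lost through C-silylation, hydrolysis or ionisation of the allylic C2–O bond.
- Fallback: it moves the creation of the quaternary centre behind the rearrangement. It sets out from 29 and comes back at 36. Lactone 29, whose ketene acetal carbon C5 carries only hydrogen, is rearranged under the conditions of step 23 to the C5–H silyl ester F5. CsF and MeI in DMF convert this into the methyl ester F6. Its enolate (LiN(iPr)2) adds to 25 on the face away from the large ring A substituent to give the quaternary aldol adduct F7. MsCl and Et3N give the vinyl methyl ester F8, and iBu2AlH reduces it to 36.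

3. Step 4.
- What may go wrong: halide capture of the bromonium ion, attack of Br+ on the wrong alkene, ester participation at the C11 cation, unselective proton loss, or poor separation of the diastereomers.
- Fallback: carbon–carbon bond formation is separated from bromine introduction. It sets out from 5 and comes back at 6. Cyclisation with Hg(OTf)2 and N,N-dimethylaniline in MeNO2 at −20 °C, followed by aq. NaCl, gives the equatorial organomercury chloride F9. Its diastereomers are separated as before. Bromodemercuration (Br2, LiBr, pyridine, O2, 0 °C) replaces mercury by bromine with retention to give 6.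

Further compounds
F1 | step 26 | enol ether tosylate | COC1=CC[C@@H](C(C)C)[C@@]2(COS(=O)(=O)c4ccc(C)cc4)C=C[C@@]3(C)[C@H]([C@H]12)C(C)=CC[C@@H]3Br
F2 | step 26 | keto tosylate | O=C1CC[C@@H](C(C)C)[C@@]2(COS(=O)(=O)c4ccc(C)cc4)C=C[C@@]3(C)[C@H]([C@H]12)C(C)=CC[C@@H]3Br
F3 | step 26 | norbornanone | O=C1[C@H]2C[C@@H](C(C)C)[C@]3(C=C[C@@]4(C)[C@H]([C@H]13)C(C)=CC[C@@H]4Br)C2
F4 | step 26 | endo alcohol | O[C@H]1[C@H]2C[C@@H](C(C)C)[C@]3(C=C[C@@]4(C)[C@H]([C@H]13)C(C)=CC[C@@H]4Br)C2
F5 | step 23 | C5–H silyl ester | COC1=CC[C@@H](C(C)C)[C@H](C(=O)O[Si](C)(C)C(C)(C)C)[C@@H]1[C@@H]2C(C)=CC[C@H](Br)[C@@]2(C)C=C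
F6 | step 23 | methyl ester | COC1=CC[C@@H](C(C)C)[C@H](C(=O)OC)[C@@H]1[C@@H]2C(C)=CC[C@H](Br)[C@@]2(C)C=C
F7 | step 23 | quaternary aldol adduct | COC1=CC[C@@H](C(C)C)[C@](C(O)C[Se]c3ccccc3)(C(=O)OC)[C@@H]1[C@@H]2C(C)=CC[C@H](Br)[C@@]2(C)C=C
F8 | step 23 | vinyl methyl ester | COC1=CC[C@@H](C(C)C)[C@](C=C)(C(=O)OC)[C@@H]1[C@@H]2C(C)=CC[C@H](Br)[C@@]2(C)C=C
F9 | step 4 | equatorial organomercury chloride | O=C(OC[C@@H]1C(C)=CC[C@H]([Hg]Cl)[C@@]1(C)CO[Si](c2ccccc2)(c2ccccc2)C(C)(C)C)[C@@]34CC[C@@](C)(C(=O)O3)C4(C)C
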